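## Retrosynthetic overview
1. The C5 isobutyryl group goes on last, by C-acylation of trione 34. C5 is its only enolisable carbon, and the acidic C5–H settles under thermodynamic control.
2. The eight-membered carbocycle closes at C6–C7 by an intramolecular aldol addition of a regiospecific samarium enolate (from a C–Br bond) onto the side-chain aldehyde. The tether from C1 fixes C7.
3. Quaternary C1 comes from prenylation of a 3-alkyl tetronic acid, anti to the prenyl group on the neighbouring stereocentre. That relay centre derives from (S)-glycidate and is erased afterwards.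
4. The fragments join at C1–C2 by reductive Knoevenagel alkylation of tetronic acid 17 with aldehyde 12.
5. Aldehyde 12 (C3, C4) comes from a geranyl ester by an enantioselective boron Ireland–Claisen rearrangement, and 17 from methyl (S)-glycidate. Ring order: furanone first (step 9), carbocycle second (step 17).

Target numbering: 8-oxabicyclo[5.2.1]decane, with C1 and C7 the bridgeheads, O8, C9 the lactone C=O and C10 the bridging ketone.

Assumption: the (R,R)-diazaborolidine 7 gives the (2R,3S)-acid 10 (if the sense is opposite, the equally available (S,S)-diamine is used and nothing else changes), and the natural 5R epimer is the thermodynamic one at the acidic C5–H.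

## Route

Step 1
Reactants: 1 geranyl acetate; 2 prenyl bromide
Product: 3 geranyl 5-methylhex-4-enoate
Conditions: LDA (1.05 equiv), THF/DMPU, −78 °C; then 2, −78 to −40 °C
Reagents that add atoms: none
Why: Kinetic ester enolate alkylation (SN2 at the primary allylic bromide) is faster at low temperature than self-condensation or a [3,3] shift of the lithium enolate, and no stereocentre is formed while the E-alkene is untouched.

Step 2
Reactants: 4 (1R,2R)-1,2-diphenylethane-1,2-diamine; 5 3,5-bis(trifluoromethyl)benzenesulfonyl chloride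
Product: 6 (1R,2R)-N,N'-bis[3,5-bis(trifluoromethyl)phenylsulfonyl]-1,2-diphenylethane-1,2-diamine
Conditions: 5 (2.1 equiv), Et3N, DMAP (cat.), CH2Cl2, 0 °C to rt
Reagents that add atoms: none
Why: Double N-sulfonylation of the C2-symmetric diamine leaves both stereocentres untouched.

Step 3
Reactants: 6 bis-sulfonamide
Product: 7 (4R,5R)-2-bromo-1,3-bis[3,5-bis(trifluoromethyl)phenylsulfonyl]-4,5-diphenyl-1,3,2-diazaborolidine
Conditions: BBr3 (1.0 equiv), CH2Cl2, rt; volatiles removed in vacuo
Reagents that add atoms: boron tribromide, BrB(Br)Br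
Why: Aminolysis of two B–Br bonds by the acidic sulfonamide N–H groups closes the diazaborolidine, and evaporation of HBr drives it to completion.

Step 4
Reactants: 3 geranyl 5-methylhex-4-enoate; 7 bromodiazaborolidine
Product: 10 (2R,3S)-3-ethenyl-3,7-dimethyl-2-(3-methylbut-2-en-1-yl)oct-6-enoic acid, via Z(O)-boron ketene acetal 8 (not isolated), via acyloxyborane 9 (not isolated)
Conditions: 7 (1.1 equiv), i-Pr2NEt, CH2Cl2, −78 °C; then −20 to 4 °C, 2–4 d; aqueous work-up
Reagents that add atoms: none
Why: In this enantioselective Ireland–Claisen rearrangement, soft enolisation with Hünig's base in CH2Cl2 gives the Z(O)-boron ketene acetal, the chair [3,3] transition state on the E-geranyl alkene places prenyl and homoprenyl both equatorial and so sets the C2/C3 relative configuration (tertiary next to quaternary), and the C2-symmetric ligand on boron selects the enolate face and so the absolute configuration.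

Step 5
Reactants: 10 acid
Product: 11 (2R,3S)-3-ethenyl-3,7-dimethyl-2-(3-methylbut-2-en-1-yl)oct-6-en-1-ol
Conditions: LiAlH4, Et2O, 0 °C to rt; Fieser work-up
Reagents that add atoms: none
Why: Hydride reduction of the carboxylic acid touches neither the isolated alkenes nor either stereocentre.

Step 6
Reactants: 11 alcohol
Product: 12 (2R,3S)-3-ethenyl-3,7-dimethyl-2-(3-methylbut-2-en-1-yl)oct-6-enal
Conditions: Dess–Martin periodinane, pyridine, CH2Cl2, 0 °C
Reagents that add atoms: none
Why: Buffered Dess–Martin oxidation stops at the aldehyde and does not epimerise the hindered α-stereocentre.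

Step 7
Reactants: 13 methyl (2S)-oxirane-2-carboxylate; 14 2-methylprop-1-en-1-ylmagnesium bromide
Product: 15 methyl (2S)-2-hydroxy-5-methylhex-4-enoate
Conditions: CuBr·SMe2 (15 mol %), THF, −78 to −40 °C; H2O quench
Reagents that add atoms: none
Why: Copper-catalysed SN2 opening of the epoxide at the unsubstituted C3 outruns ester addition at low temperature, builds the prenyl group, and keeps the S configuration because the C2–O bond is never broken.

Step 8
Reactants: 15 hydroxy ester
Product: 16 methyl (2S)-2-acetoxy-5-methylhex-4-enoate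
Conditions: Ac2O, pyridine, DMAP (cat.), CH2Cl2, 0 °C to rt
Reagents that add atoms: acetic anhydride, CC(=O)OC(C)=O
Why: Simple O-acylation supplies the two-carbon unit (future C1 and C9) without touching the stereocentre.

Step 9
Reactants: 16 acetoxy ester
Product: 17 (5S)-4-hydroxy-5-(3-methylbut-2-en-1-yl)furan-2(5H)-one
Conditions: LiHMDS (2.3 equiv), THF, −78 to 0 °C; 1 M HCl
Reagents that add atoms: none
Why: In this Dieckmann (intramolecular Claisen) condensation the acetate enolate attacks the methyl ester to close the five-membered ring, and the product is held as its tetronate anion, which shields C5–H from deprotonation so 5S is retained.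

Step 10
Reactants: 18 prenol (3-methylbut-2-en-1-ol)
Product: 19 methyl 3-methylbut-2-en-1-yl carbonate
Conditions: ClCO2Me, pyridine, CH2Cl2, 0 °C
Reagents that add atoms: methyl chloroformate, COC(=O)Cl
Why: O-acylation with the chloroformate gives a prenyl donor that generates its own base (methoxide) on ionisation with Pd(0).

Step 11
Reactants: 12 aldehyde; 17 tetronic acid
Product: 21 (5S)-3-[(2S,3S)-3-ethenyl-3,7-dimethyl-2-(3-methylbut-2-en-1-yl)oct-6-en-1-yl]-4-hydroxy-5-(3-methylbut-2-en-1-yl)furan-2(5H)-one, via 3-alkylidenefurandione 20 (not isolated)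
Conditions: L-proline (20 mol %), Hantzsch ester (1.1 equiv), CH2Cl2, rt to 40 °C
Reagents that add atoms: none
Why: In this three-component reductive alkylation, Knoevenagel condensation gives the very electrophilic alkylidene, which the Hantzsch ester reduces by conjugate hydride transfer faster than it can add a second tetronic acid or lose its γ-proton, so the C1–C2 bond forms with all three stereocentres kept.

Step 12
Reactants: 21 vinyl tetronic acid
Product: 23 (5S)-4-hydroxy-3-[(2S,3S)-3-(2-hydroxyethyl)-3,7-dimethyl-2-(3-methylbut-2-en-1-yl)oct-6-en-1-yl]-5-(3-methylbut-2-en-1-yl)furan-2(5H)-one, via bis(9-BBN) adduct 22 (not isolated)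
Conditions: 9-BBN (2.3 equiv), THF, 0 °C to rt; NaOH, H2O2, 0 °C; 1 M HCl
Reagents that add atoms: hydrogen peroxide, OO
Why: In this hydroboration–oxidation 9-BBN picks the single monosubstituted alkene over the three trisubstituted ones and places boron on the terminal carbon, and the tetronic acid passes through as its O-borinate and then as the inert tetronate anion, so the alkaline peroxide does no damage at this stage.

Step 13
Reactants: 23 hydroxy tetronic acid; 19 methyl prenyl carbonate
Product: 24 (3R,5S)-3-[(2S,3S)-3-(2-hydroxyethyl)-3,7-dimethyl-2-(3-methylbut-2-en-1-yl)oct-6-en-1-yl]-3,5-bis(3-methylbut-2-en-1-yl)furan-2,4(3H,5H)-dione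
Conditions: Pd(PPh3)4 (5 mol %), 19 (1.2 equiv), THF, 0 °C to rt; minor C3 epimer removed by chromatography
Reagents that add atoms: none
Why: In this Tsuji–Trost allylic alkylation the soft hindered tetronate attacks the unsubstituted terminus of the π-prenyl-palladium complex, any O-prenyl product re-ionises and funnels to carbon, and attack on the planar ring from the face anti to the C5 prenyl group (1,3-induction) sets the quaternary 3R centre (C1 of the target).

Step 14
Reactants: 24 furandione alcohol
Product: 27 (3R)-5-bromo-3-[(2S,3S)-3-(2-hydroxyethyl)-3,7-dimethyl-2-(3-methylbut-2-en-1-yl)oct-6-en-1-yl]-3,5-bis(3-methylbut-2-en-1-yl)furan-2,4(3H,5H)-dione (C5 epimers), via bis(trimethylsilyl) enol ether 25 (not isolated), via bromo ketone TMS ether 26 (not isolated)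
Conditions: TMSOTf (2.5 equiv), Et3N, CH2Cl2, 0 °C, cold NaHCO3 wash; NBS (1.05 equiv), THF, −78 °C; aq. citric acid, 0 °C
Reagents that add atoms: N-bromosuccinimide, O=C1CCC(=O)N1Br
Why: Soft enolisation can give only one silyl enol ether because C3 is quaternary, electrophilic α-bromination of that electron-rich alkene at −78 °C is far faster than attack on the trisubstituted alkenes, and the relay stereocentre C5 is destroyed on purpose since both bromide epimers give the same enolate later.

Step 15
Reactants: 27 bromo alcohol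
Product: 28 (3R)-5-bromo-3-[(2S,3S)-3,7-dimethyl-2-(3-methylbut-2-en-1-yl)-3-(2-oxoethyl)oct-6-en-1-yl]-3,5-bis(3-methylbut-2-en-1-yl)furan-2,4(3H,5H)-dione (C5 epimers)
Conditions: Dess–Martin periodinane, CH2Cl2, 0 °C to rt; used at once
Reagents that add atoms: none
Why: Dess–Martin oxidation is non-basic and free of Lewis acid, so the tertiary bromide does not eliminate and the citronellal-like aldehyde does not undergo an ene cyclisation.

Step 16
Reactants: 29 samarium metal; 30 1,2-diiodoethane
Product: 31 samarium(II) iodide (0.1 M in THF)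
Conditions: THF, rt, argon
Reagents that add atoms: none
Why: Samarium(0) reduces the vicinal diiodide with loss of ethene, giving a fresh titrated solution of the one-electron reductant.

Step 17
Reactants: 28 bromo aldehyde; 31 samarium(II) iodide
Product: 33 (1R,3S,4S,7S)-6-hydroxy-4-methyl-1,3,7-tris(3-methylbut-2-en-1-yl)-4-(4-methylpent-3-en-1-yl)-8-oxabicyclo[5.2.1]decane-9,10-dione (C6 epimers), via samarium(III) enolate 32 (not isolated)
Conditions: 31 (2.2 equiv), THF, 0.005 M in 28, −78 °C, 30 min; H2O quench at −78 °C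
Reagents that add atoms: none
Why: Two-electron reduction of the C–Br bond gives the samarium(III) enolate regiospecifically and without base (so the enolisable aldehyde is never deprotonated and cannot attack the lactone or ketone through six-membered transition states), Sm(III) binds enolate and aldehyde together and templates the intramolecular aldol addition (Reformatsky-type enolate generation, precedented for eight-membered rings), and because the five-atom tether hangs from C1 the C6–C7 bond can form only on that face, which sets 7S.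

Step 18
Reactants: 33 aldol
Product: 34 (1R,3S,4S,7S)-4-methyl-1,3,7-tris(3-methylbut-2-en-1-yl)-4-(4-methylpent-3-en-1-yl)-8-oxabicyclo[5.2.1]decane-6,9,10-trione
Conditions: Dess–Martin periodinane, pyridine, CH2Cl2, rt
Reagents that add atoms: none
Why: Dess–Martin oxidation converges both carbinol epimers to the C6 ketone under conditions free of nucleophiles, so neither retro-aldol nor retro-Claisen cleavage of the non-enolisable tricarbonyl can occur.

Step 19
Reactants: 35 isobutyryl chloride; 36 1H-benzotriazole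
Product: 37 1-(2-methylpropanoyl)-1H-benzotriazole
Conditions: Et3N, CH2Cl2, 0 °C to rt
Reagents that add atoms: none
Why: N-acylation gives a neutral, storable acyl donor that acylates carbon rather than oxygen of magnesium enolates.

Step 20
Reactants: 34 trione; 37 1-isobutyrylbenzotriazole
Product: 39 (1R,3S,4R,5R,7S)-4-methyl-1,3,7-tris(3-methylbut-2-en-1-yl)-4-(4-methylpent-3-en-1-yl)-5-(2-methylpropanoyl)-8-oxabicyclo[5.2.1]decane-6,9,10-trione, via magnesium enolate 38 (not isolated)
Conditions: MgBr2·OEt2 (2.5 equiv), i-Pr2NEt (3 equiv), 37 (1.5 equiv), CH2Cl2, rt; 1 M HCl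
Reagents that add atoms: none
Why: In this soft-enolisation Claisen-type C-acylation, C5–H2 is the only enolisable position of 34, Mg(II) chelation lets Hünig's base remove it, every equilibrium drains into the chelated β-diketone enolate 38, and protonation followed by equilibration through the enol leaves the thermodynamic 5R epimer with the isobutyryl group trans to the neighbouring homoprenyl chain.

## Compound list
1 | geranyl acetate | CC(C)=CCC/C(C)=C/COC(C)=O | starting material
2 | prenyl bromide | CC(C)=CCBr | starting material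
3 | geranyl 5-methylhex-4-enoate | CC(C)=CCC/C(C)=C/COC(=O)CCC=C(C)C | intermediate
4 | (1R,2R)-1,2-diphenylethane-1,2-diamine | N[C@H](c1ccccc1)[C@H](N)c1ccccc1 | starting material
5 | 3,5-bis(trifluoromethyl)benzenesulfonyl chloride | O=S(=O)(Cl)c1cc(C(F)(F)F)cc(C(F)(F)F)c1 | starting material
6 | (1R,2R)-N,N'-bis[3,5-bis(trifluoromethyl)phenylsulfonyl]-1,2-diphenylethane-1,2-diamine | O=S(=O)(N[C@H](c1ccccc1)[C@H](NS(=O)(=O)c1cc(C(F)(F)F)cc(C(F)(F)F)c1)c1ccccc1)c1cc(C(F)(F)F)cc(C(F)(F)F)c1 | intermediate
7 | (4R,5R)-2-bromo-1,3-bis[3,5-bis(trifluoromethyl)phenylsulfonyl]-4,5-diphenyl-1,3,2-diazaborolidine | BrB1N(S(=O)(=O)c2cc(C(F)(F)F)cc(C(F)(F)F)c2)[C@H](c2ccccc2)[C@@H](c2ccccc2)N1S(=O)(=O)c1cc(C(F)(F)F)cc(C(F)(F)F)c1 | intermediate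
8 | Z(O)-boron ketene acetal of 3 (prenyl CH2 cis to O–B) | CC(C)=CCC/C(C)=C/CO/C(OB1N(S(=O)(=O)c2cc(C(F)(F)F)cc(C(F)(F)F)c2)[C@H](c2ccccc2)[C@@H](c2ccccc2)N1S(=O)(=O)c1cc(C(F)(F)F)cc(C(F)(F)F)c1)=C/CC=C(C)C | intermediate
9 | acyloxyborane of acid 10 | CC(C)=CCC[C@](C=C)(C)[C@@H](CC=C(C)C)C(=O)OB1N(S(=O)(=O)c2cc(C(F)(F)F)cc(C(F)(F)F)c2)[C@H](c2ccccc2)[C@@H](c2ccccc2)N1S(=O)(=O)c1cc(C(F)(F)F)cc(C(F)(F)F)c1 | intermediate
10 | (2R,3S)-3-ethenyl-3,7-dimethyl-2-(3-methylbut-2-en-1-yl)oct-6-enoic acid | CC(C)=CCC[C@](C=C)(C)[C@@H](CC=C(C)C)C(=O)O | intermediate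
11 | (2R,3S)-3-ethenyl-3,7-dimethyl-2-(3-methylbut-2-en-1-yl)oct-6-en-1-ol | CC(C)=CCC[C@](C=C)(C)[C@@H](CC=C(C)C)CO | intermediate
12 | (2R,3S)-3-ethenyl-3,7-dimethyl-2-(3-methylbut-2-en-1-yl)oct-6-enal | CC(C)=CCC[C@](C=C)(C)[C@@H](CC=C(C)C)C=O | intermediate
13 | methyl (2S)-oxirane-2-carboxylate | COC(=O)[C@@H]1CO1 | starting material
14 | 2-methylprop-1-en-1-ylmagnesium bromide | CC(C)=C[Mg]Br | starting material
15 | methyl (2S)-2-hydroxy-5-methylhex-4-enoate | COC(=O)[C@@H](O)CC=C(C)C | intermediate
16 | methyl (2S)-2-acetoxy-5-methylhex-4-enoate | COC(=O)[C@@H](OC(C)=O)CC=C(C)C | intermediate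
17 | (5S)-4-hydroxy-5-(3-methylbut-2-en-1-yl)furan-2(5H)-one | O=C1C=C(O)[C@H](CC=C(C)C)O1 | intermediate
18 | prenol | CC(C)=CCO | starting material
19 | methyl 3-methylbut-2-en-1-yl carbonate | COC(=O)OCC=C(C)C | intermediate
20 | (5S)-3-alkylidene-5-prenylfuran-2,4-dione from 12 and 17 (alkene geometry open) | CC(C)=CCC[C@](C=C)(C)[C@@H](CC=C(C)C)C=C1C(=O)O[C@@H](CC=C(C)C)C1=O | intermediate
21 | (5S)-3-[(2S,3S)-3-ethenyl-3,7-dimethyl-2-prenyloct-6-en-1-yl]-4-hydroxy-5-prenylfuran-2(5H)-one | CC(C)=CCC[C@](C=C)(C)[C@@H](CC=C(C)C)CC1=C(O)[C@H](CC=C(C)C)OC1=O | intermediate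
22 | bis(9-BBN) adduct of 21 (terminal C–B, enol O–B) | CC(C)=CCC[C@](CCB1C2CCCC1CCC2)(C)[C@@H](CC=C(C)C)CC1=C(OB2C3CCCC2CCC3)[C@H](CC=C(C)C)OC1=O | intermediate
23 | (5S)-4-hydroxy-3-[(2S,3S)-3-(2-hydroxyethyl)-3,7-dimethyl-2-prenyloct-6-en-1-yl]-5-prenylfuran-2(5H)-one | CC(C)=CCC[C@](CCO)(C)[C@@H](CC=C(C)C)CC1=C(O)[C@H](CC=C(C)C)OC1=O | intermediate
24 | (3R,5S)-3-[(2S,3S)-3-(2-hydroxyethyl)-3,7-dimethyl-2-prenyloct-6-en-1-yl]-3,5-diprenylfuran-2,4(3H,5H)-dione | CC(C)=CCC[C@](CCO)(C)[C@@H](CC=C(C)C)C[C@@]1(CC=C(C)C)C(=O)O[C@@H](CC=C(C)C)C1=O | intermediate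
25 | bis(trimethylsilyl) derivative of 24 (primary O-TMS, C4 enol O-TMS) | CC(C)=CCC[C@](CCO[Si](C)(C)C)(C)[C@@H](CC=C(C)C)C[C@@]1(CC=C(C)C)C(=O)OC(CC=C(C)C)=C1O[Si](C)(C)C | intermediate
26 | 5-bromo furandione, primary TMS ether (C5 epimers) | CC(C)=CCC[C@](CCO[Si](C)(C)C)(C)[C@@H](CC=C(C)C)C[C@@]1(CC=C(C)C)C(=O)OC(Br)(CC=C(C)C)C1=O | intermediate
27 | (3R)-5-bromo furandione alcohol (C5 epimers) | CC(C)=CCC[C@](CCO)(C)[C@@H](CC=C(C)C)C[C@@]1(CC=C(C)C)C(=O)OC(Br)(CC=C(C)C)C1=O | intermediate
28 | (3R)-5-bromo furandione aldehyde (C5 epimers) | CC(C)=CCC[C@](CC=O)(C)[C@@H](CC=C(C)C)C[C@@]1(CC=C(C)C)C(=O)OC(Br)(CC=C(C)C)C1=O | intermediate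
29 | samarium | [Sm] | starting material
30 | 1,2-diiodoethane | ICCI | starting material
31 | samarium(II) iodide | [Sm+2].[I-].[I-] | intermediate
32 | samarium(III) enolate of the furandione aldehyde | CC(C)=CCC[C@](CC=O)(C)[C@@H](CC=C(C)C)C[C@@]1(CC=C(C)C)C(=O)OC(CC=C(C)C)=C1O[Sm](I)I | intermediate
33 | (1R,3S,4S,7S)-6-hydroxy-4-methyl-1,3,7-triprenyl-4-(4-methylpent-3-en-1-yl)-8-oxabicyclo[5.2.1]decane-9,10-dione (C6 epimers) | CC(C)=CCC[C@]1(C)[C@@H](CC=C(C)C)C[C@@]2(CC=C(C)C)C(=O)O[C@@](CC=C(C)C)(C(O)C1)C2=O | intermediate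
34 | (1R,3S,4S,7S)-4-methyl-1,3,7-triprenyl-4-(4-methylpent-3-en-1-yl)-8-oxabicyclo[5.2.1]decane-6,9,10-trione | CC(C)=CCC[C@]1(C)[C@@H](CC=C(C)C)C[C@@]2(CC=C(C)C)C(=O)O[C@@](CC=C(C)C)(C(=O)C1)C2=O | intermediate
35 | isobutyryl chloride | CC(C)C(=O)Cl | starting material
36 | 1H-benzotriazole | c1ccc2[nH]nnc2c1 | starting material
37 | 1-(2-methylpropanoyl)-1H-benzotriazole | CC(C)C(=O)n1nnc2ccccc12 | intermediate
38 | bromomagnesium enolate of 39 | CC(C)=CCC[C@]1(C)[C@@H](CC=C(C)C)C[C@@]2(CC=C(C)C)C(=O)O[C@@](CC=C(C)C)(C(=O)C1=C([O-])C(C)C)C2=O.[Mg+2].[Br-] | intermediate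
39 | (1R,3S,4R,5R,7S)-4-methyl-1,3,7-tris(3-methylbut-2-en-1-yl)-4-(4-methylpent-3-en-1-yl)-5-(2-methylpropanoyl)-8-oxabicyclo[5.2.1]decane-6,9,10-trione | CC(C)=CCC[C@]1(C)[C@@H](CC=C(C)C)C[C@@]2(CC=C(C)C)C(=O)O[C@@](CC=C(C)C)(C(=O)[C@H]1C(=O)C(C)C)C2=O | target

## Counts
Total step count: 20.
Longest linear sequence: 13 steps (2, 3, 4, 5, 6, 11, 12, 13, 14, 15, 17, 18, 20, counted through the controller line). It is 12 steps from geranyl acetate and 11 from methyl (S)-glycidate.

## Three steps most likely to fail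

**Step 17 (eight-membered ring closure).** The samarium enolate may simply be protonated, or may react intermolecularly, before it reaches the aldehyde.

The fallback sets out from 24 and comes back at 34, replacing steps 14–18. The primary alcohol of 24 is oxidised with TEMPO/PhI(OAc)2 in MeCN–water to the carboxylic acid F1. This is coupled with N,O-dimethylhydroxylamine (EDC, N-methylmorpholine) to the Weinreb amide F2.

KHMDS in THF at −78 °C under high dilution then removes only the furandione C5–H, which is far more acidic than the amide α-CH2. The enolate acylates on the amide. The chelated tetrahedral intermediate survives until the quench, so no retro-Claisen is possible, and 34 is released directly at the ketone oxidation level.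

**Step 13 (quaternary C1: C versus O attack, linear versus branched, facial selectivity).**

The fallback sets out from 23 and comes back at 24. The tetronic acid is O-alkylated with allyl bromide and CsF in DMF to the 4-allyloxybutenolide F3. Heating in toluene at 110 °C brings about a Claisen rearrangement. The allyl group is delivered suprafacially from O4 to C3, on the face away from the directly adjacent C5 prenyl group, giving the C3-allyl furandione F4.

Cross metathesis in 2-methyl-2-butene with the Hoveyda–Grubbs second-generation catalyst converts allyl into prenyl and gives 24. The existing prenyl and homoprenyl groups exchange degenerately under these conditions.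

**Step 20 (C-acylation at the hindered C5 next to quaternary C4).** O-acylation or no reaction is possible.

The fallback sets out from 34 and comes back at 39. The lithium enolate (LiHMDS, THF, −78 °C) is added to isobutyraldehyde, a small electrophile that reacts only with carbon nucleophiles, to give the β-hydroxy ketone F5. Dess–Martin oxidation then gives the β-diketone 39, whose C5 centre equilibrates as in the main route.

## Further compounds
F1 | step 17 | carboxylic acid from 24 (CH2OH oxidised to CO2H; 3R,5S furandione, 2S,3S side chain) | CC(C)=CCC[C@](CC(=O)O)(C)[C@@H](CC=C(C)C)C[C@@]1(CC=C(C)C)C(=O)O[C@@H](CC=C(C)C)C1=O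
F2 | step 17 | N-methoxy-N-methylamide of F1 | CC(C)=CCC[C@](CC(=O)N(C)OC)(C)[C@@H](CC=C(C)C)C[C@@]1(CC=C(C)C)C(=O)O[C@@H](CC=C(C)C)C1=O
F3 | step 13 | (5S)-4-allyloxy-3-[(2S,3S)-3-(2-hydroxyethyl)-3,7-dimethyl-2-prenyloct-6-en-1-yl]-5-prenylfuran-2(5H)-one | CC(C)=CCC[C@](CCO)(C)[C@@H](CC=C(C)C)CC1=C(OCC=C)[C@H](CC=C(C)C)OC1=O
F4 | step 13 | 3-allyl analogue of 24 (same spatial arrangement at C3 and C5) | CC(C)=CCC[C@](CCO)(C)[C@@H](CC=C(C)C)C[C@@]1(CC=C)C(=O)O[C@@H](CC=C(C)C)C1=O
F5 | step 20 | 5-(1-hydroxy-2-methylpropyl) derivative of 34 (C5 and carbinol epimers) | CC(C)=CCC[C@]1(C)[C@@H](CC=C(C)C)C[C@@]2(CC=C(C)C)C(=O)O[C@@](CC=C(C)C)(C(=O)C1C(O)C(C)C)C2=O
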